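**Retrosynthetic overview**
1. Feature: on ring C (C8, C9, C11, C12, C13, C14) the oxygen on C11 and the oxygenated CH2 (C17) on quaternary C8 are both β-axial and 1,3-related through C9. C17 is therefore delivered to C8 from O11 through an O–SiMe2–CH2 tether by radical 6-exo closure onto a C8=C14–C15O2Me enoate, and Tamao oxidation then gives the 11β,17-diol.
2. Endgame: O17 isovalerate; acid closes O11 onto the C16 acetal carbon (the O11–C16 oxabicyclic ring, closed last); C16 acetate; C15 carbinol to aldehyde.
3. Ring C is closed before the key step by intramolecular Horner–Wadsworth–Emmons olefination of a C8 ketone with a C14 phosphonoacetate (C8=C14).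
4. Chain on C9: C11–C12 by chelation-controlled allylation of an 8α-hydroxy C11 aldehyde; C13–C16 by trans vinyl addition to a dihydropyranone made by acrylate ring-closing metathesis. C12 and C17 of (+)-sclareolide are excised (NaIO4; dehydration and ozonolysis).
5. Ring order: A and B (sclareolide), temporary δ-lactone, ring C, siloxane ring (key step), O11–C16 acetal ring.

Key step: step 15

Remark: isocopalane numbering is used throughout (C1–C10 decalin; C15 on C14; C16 on C13; C17 on C8; C18, C19 on C4; C20 on C10); α is the face of H5 and H9, β the face of the C20 methyl.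
Remark: compounds 21, 23, 27 and 29 hold O11 1,3-diaxial to the C16 dimethyl acetal and are kept from acid (amine-deactivated silica) until step 20 uses that closure.

**Step 1**
Reactants: 1 (+)-sclareolide
Product: 2 11-hydroxysclareolide (OH on C11 on the α-face; this centre is lost in step 3)
Conditions: KN(SiMe3)2, THF, −78 °C; 2-(phenylsulfonyl)-3-phenyloxaziridine, −78 °C; aq. NH4Cl
Reagents that add atoms: 2-(phenylsulfonyl)-3-phenyloxaziridine, O=S(=O)(c1ccccc1)N1OC1c1ccccc1
Why: Electrophilic α-hydroxylation of the potassium lactone enolate by the N-sulfonyloxaziridine should place oxygen on C11 from the face away from the axial C17 and C20 methyls, which prepares the C11–C12 glycol cleavage.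

**Step 2**
Reactants: 2 11-hydroxysclareolide
Product: 3 13,14,15,16-tetranorlabdane-8α,11,12-triol
Conditions: LiAlH4, THF, 0 to 20 °C
Reagents that add atoms: none
Why: Hydride reduction of the lactone (LiAlH4 reduction of an ester) should give the C11–C12 vicinal diol beside the untouched tertiary 8α-OH, with no stereocentre created.

**Step 3**
Reactants: 3 13,14,15,16-tetranorlabdane-8α,11,12-triol
Product: 4 8α-hydroxy-12,13,14,15,16-pentanorlabdan-11-al
Conditions: NaIO4, THF/H2O, 0 to 20 °C
Reagents that add atoms: none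
Why: Glycol cleavage (Malaprade reaction) removes C12 as formaldehyde and leaves C11 as the aldehyde on C9, while the tertiary 8α-OH is 1,3 to C11 and cannot be cleaved and the neutral medium should spare the β-hydroxy aldehyde from dehydration.

**Step 4**
Reactants: 4 8α-hydroxy-12,13,14,15,16-pentanorlabdan-11-al; 5 allyl bromide
Product: 6 (11S)-homoallylic 8α,11-diol
Conditions: allyl bromide, In powder, THF/H2O (1:1), 20 °C
Reagents that add atoms: allyl bromide (5), C=CCBr
Why: In this Barbier allylation the metal bridging 8α-OH and the aldehyde oxygen should hold C11=O syn to C8–O, so that the allyl group adds to the face opposite the axial C17 and C20 methyls and sets C11 as S, the future 11β-oxygen.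

**Step 5**
Reactants: 6 (11S)-homoallylic 8α,11-diol; 7 acryloyl chloride
Product: 8 11-O-acrylate of 6
Conditions: acryloyl chloride, iPr2NEt, DMAP (cat.), CH2Cl2, −20 to 0 °C
Reagents that add atoms: acryloyl chloride (7), C=CC(=O)Cl
Why: Esterification with the acid chloride should occur only at the secondary C11–OH because the tertiary 8α-OH is far more hindered, and no stereocentre changes.

**Step 6**
Reactants: 8 11-O-acrylate of 6
Product: 9 (6S)-6-substituted 5,6-dihydro-2H-pyran-2-one (ring O11–C15–C14=C13–C12–C11; 8α-OH kept)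
Conditions: second-generation Grubbs catalyst RuCl2(=CHPh)(H2IMes)(PCy3) (5 mol %), CH2Cl2, 40 °C, 0.005 M
Reagents that add atoms: none
Why: Ring-closing metathesis of the acrylate with the terminal allyl alkene should close the six-membered unsaturated δ-lactone with loss of ethene, and no second alkene competes because C8 is still a saturated carbinol.

**Step 7**
Reactants: 9 (6S)-6-substituted 5,6-dihydro-2H-pyran-2-one
Product: 10 dihydropyranone with exocyclic C8=C17 methylene
Conditions: SOCl2, pyridine, CH2Cl2, −78 °C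
Reagents that add atoms: none
Why: E2 dehydration through the chlorosulfite of the equatorial 8α-OH, which has no antiperiplanar ring hydrogen, should take a hydrogen from the C17 methyl and give the exocyclic alkene that is later cleaved to the C8 ketone.

**Step 8**
Reactants: 10 dihydropyranone with exocyclic C8=C17 methylene; 11 vinylmagnesium bromide
Product: 12 (4R,6S)-4-vinyl δ-lactone (vinyl on C13; trans to the C11 substituent)
Conditions: vinylmagnesium bromide, CuBr·SMe2 (10 mol %), THF, −78 to −40 °C; aq. NH4Cl
Reagents that add atoms: vinylmagnesium bromide (11), C=C[Mg]Br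
Why: CuBr·SMe2-catalysed conjugate addition of the Grignard reagent should proceed by axial attack anti to the pseudoequatorial C11 substituent, giving the 4,6-trans lactone and so setting C13 with its new carbon (C16) on the side that becomes β in ring C.

**Step 9**
Reactants: 12 (4R,6S)-4-vinyl δ-lactone
Product: 15 methyl ester 11-O-triethylsilyl ether, via potassium hydroxy carboxylate 13 (not isolated), via hydroxy methyl ester 14 (not isolated)
Conditions: KOH, MeOH/H2O, 20 °C, evaporate; MeI, DMF, 20 °C; then Et3SiCl, imidazole, 0 to 20 °C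
Reagents that add atoms: potassium hydroxide, [K+].[OH-]; iodomethane, CI; chlorotriethylsilane, CC[Si](Cl)(CC)CC
Why: Saponification opens the δ-lactone irreversibly, O-alkylation of the carboxylate gives the methyl ester without acid, and immediate silylation of the freed C11–OH prevents relactonisation, all without touching a stereocentre.

**Step 10**
Reactants: 15 methyl ester 11-O-triethylsilyl ether
Product: 17 C14 diethyl phosphonate (C14 epimers), via C14 diethyl phosphonite 16 (not isolated)
Conditions: LiN(iPr)2, THF, −78 °C; ClP(OEt)2, −78 to 0 °C; then 30% H2O2, 0 °C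
Reagents that add atoms: diethyl chlorophosphite, CCOP(Cl)OCC; hydrogen peroxide, OO
Why: C-Phosphinylation of the ester enolate with the trivalent phosphorus chloride followed by oxidation to the phosphonate should place the olefination handle on C14, whose new centre forms as a mixture and is lost in step 12.

**Step 11**
Reactants: 17 C14 diethyl phosphonate
Product: 19 8-oxo 16,16-dimethyl acetal, via 8-oxo 16-aldehyde 18 (not isolated)
Conditions: O3, CH2Cl2/MeOH (4:1), −78 °C; Me2S, −78 to 20 °C; then HC(OMe)3, CeCl3·7H2O, MeOH, 20 °C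
Reagents that add atoms: ozone, [O-][O+]=O; trimethyl orthoformate, COC(OC)OC; methanol, CO
Why: Ozonolysis with reductive work-up cleaves both terminal alkenes at once (vinyl to the C16 aldehyde, exocyclic methylene to the C8 ketone with loss of C17), and CeCl3-mediated acetalisation with the orthoformate should protect only the aldehyde and leave the hindered ketone free.

**Step 12**
Reactants: 19 8-oxo 16,16-dimethyl acetal
Product: 20 methyl 16,16-dimethoxy-11β-(triethylsilyloxy)-17-norisocopal-8(14)-en-15-oate
Conditions: NaH, THF, 0 to 45 °C, 0.01 M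
Reagents that add atoms: none
Why: Intramolecular Horner–Wadsworth–Emmons olefination of the C8 ketone by the C14 phosphonate anion closes six-membered ring C as the tetrasubstituted C8=C14 enoate, and the β-silyloxy ketone should survive because only the far more acidic phosphonate is deprotonated.

**Step 13**
Reactants: 20 methyl 16,16-dimethoxy-11β-(triethylsilyloxy)-17-norisocopal-8(14)-en-15-oate
Product: 21 methyl 11β-hydroxy-16,16-dimethoxy-17-norisocopal-8(14)-en-15-oate
Conditions: Bu4NF, THF, 0 °C
Reagents that add atoms: none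
Why: Fluoride-mediated desilylation frees the axial 11β-OH under basic conditions in which the C16 acetal cannot exchange with it, and lactonisation onto C15 is excluded because it would put C8=C14 at a bridgehead.

**Step 14**
Reactants: 21 methyl 11β-hydroxy-16,16-dimethoxy-17-norisocopal-8(14)-en-15-oate; 22 (bromomethyl)chlorodimethylsilane
Product: 23 11β-[(bromomethyl)dimethylsilyl]oxy enoate
Conditions: ClSiMe2CH2Br, Et3N, DMAP (cat.), CH2Cl2, 0 °C; filtered through basic alumina and used at once
Reagents that add atoms: (bromomethyl)chlorodimethylsilane (22), C[Si](C)(Cl)CBr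
Why: Silyl ether formation with the small chlorosilane should still reach the hindered axial hydroxyl and attaches the radical precursor to O11 with C11 unchanged.

**Step 15**
Reactants: 23 11β-[(bromomethyl)dimethylsilyl]oxy enoate
Product: 24 tetracyclic siloxane (O11–SiMe2–C17–C8; 14α-H; 15-methyl ester; 16,16-dimethyl acetal)
Conditions: Bu3SnH (1.3 equiv), AIBN (0.2 equiv), benzene, 80 °C, syringe-pump addition over 8 h, 0.005 M
Reagents that add atoms: none
Why: The Bu3Sn radical abstracts bromine to give the nucleophilic α-silyl radical Si–CH2•, which adds to C8, the β-carbon of the C8=C14 enoate, and the ester-stabilised C14 radical then takes hydrogen from Bu3SnH to carry the chain; the closest known reaction type is the radical cyclisation of (bromomethyl)dimethylsilyl ethers of homoallylic alcohols, used with Tamao oxidation to deliver a hydroxymethyl group cis to a hydroxyl. The only ring closed is the siloxane ring O11–Si–C17–C8–C9–C11, in the 6-exo-trig mode. The new quaternary centre C8 is controlled by the tether, since the radical hangs from the axial 11β-oxygen, 1,3 to C8 through C9, and can reach only the β-lobe of C8, so C17 becomes β. The new centre C14 is set by hydrogen transfer to the α-face, opposite the new axial C17 and the β-acetal on C13, which gives 14α-H and the equatorial β-ester, also the more stable epimer. The step needs attack at C8 and not at C14 (6-exo against 7-endo), which the polarity of the enoate and the ring size secure, and it needs cyclisation to outrun direct reduction of the radical, for which the stannane is kept dilute by slow addition.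

**Step 16**
Reactants: 24 tetracyclic siloxane
Product: 25 siloxane 15-alcohol
Conditions: iBu2AlH, CH2Cl2, −78 to 0 °C; aq. potassium sodium tartrate
Reagents that add atoms: none
Why: Hydride reduction of the ester to the primary alcohol is done while O11 and O17 are still locked in the siloxane, so that O15 is told apart from them and cannot later lactonise with O17.

**Step 17**
Reactants: 25 siloxane 15-alcohol
Product: 26 siloxane 15-O-tert-butyldiphenylsilyl ether
Conditions: tBuPh2SiCl, imidazole, DMF, 20 °C
Reagents that add atoms: tert-butylchlorodiphenylsilane, CC(C)(C)[Si](Cl)(c1ccccc1)c1ccccc1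
Why: Silylation of the only free hydroxyl masks O15 with a group that should survive the basic peroxide of step 18 and the aqueous acid of step 20, so that O15 cannot compete for C16.

**Step 18**
Reactants: 26 siloxane 15-O-tert-butyldiphenylsilyl ether
Product: 27 11β,17-diol
Conditions: 30% H2O2, KF, KHCO3, THF/MeOH (1:1), 45 °C
Reagents that add atoms: hydrogen peroxide, OO
Why: Tamao oxidation of the alkoxysilane converts C17–Si into C17–OH and frees 11β-OH, revealing the cis-1,3-diol across C9 without affecting any stereocentre.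

**Step 19**
Reactants: 27 11β,17-diol; 28 3-methylbutanoyl chloride
Product: 29 17-(3-methylbutanoate)
Conditions: 3-methylbutanoyl chloride, pyridine, DMAP (cat.), CH2Cl2, 0 °C
Reagents that add atoms: 3-methylbutanoyl chloride (28), CC(C)CC(=O)Cl
Why: Esterification should take place only at the primary C17–OH, because the axial 11β-OH is shielded by the C20 methyl, the C17 arm and the C13 acetal.

**Step 20**
Reactants: 29 17-(3-methylbutanoate)
Product: 31 bridged 11β,16-lactol (16-OH exo), via 11β-hydroxy 16-aldehyde 30 (not isolated)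
Conditions: pyridinium p-toluenesulfonate, acetone/H2O (5:1), 40 °C
Reagents that add atoms: water, O
Why: Acid-catalysed acetal hydrolysis releases the C16 aldehyde, which is trapped at once by the 1,3-diaxial 11β-OH, the only free hydroxyl, as the five-membered lactol of the oxabicycle, with the C16 hydroxyl expected on the exo face away from C17.

**Step 21**
Reactants: 31 bridged 11β,16-lactol; 32 acetic anhydride
Product: 33 16-exo-acetate
Conditions: Ac2O, pyridine, DMAP (cat.), CH2Cl2, 0 to 20 °C
Reagents that add atoms: acetic anhydride (32), CC(=O)OC(C)=O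
Why: Acetylation of the lactol hydroxyl should give the exo acetate, since the anomers interconvert through the open aldehyde and the endo face of C16 is blocked by the C17 acyloxymethyl group.

**Step 22**
Reactants: 33 16-exo-acetate
Product: 34 15-alcohol
Conditions: Bu4NF, AcOH (1:1), THF, 20 °C
Reagents that add atoms: none
Why: Buffered fluoride-mediated desilylation should remove the silyl ether from O15 without cleaving the two esters or the anomeric acetate.

**Step 23**
Reactants: 34 15-alcohol
Product: 35 CNP0331370.1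
Conditions: Dess–Martin periodinane, pyridine, CH2Cl2, 20 °C
Reagents that add atoms: none
Why: Dess–Martin oxidation of the primary alcohol gives the C15 aldehyde under buffered conditions that should not epimerise C14, whose equatorial β-formyl group is also the thermodynamic configuration.

**Compound list**
1 | (+)-sclareolide | O=C1C[C@H]2[C@@](C)(CC[C@H]3C(C)(C)CCC[C@]23C)O1 | starting material
2 | 11-hydroxysclareolide (11-OH on the α-face) | O=C1[C@@H](O)[C@H]2[C@@](C)(CC[C@H]3C(C)(C)CCC[C@]23C)O1 | intermediate
3 | 13,14,15,16-tetranorlabdane-8α,11,12-triol (C11 as in 2) | OC[C@@H](O)[C@H]1[C@](C)(O)CC[C@H]2C(C)(C)CCC[C@]12C | intermediate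
4 | 8α-hydroxy-12,13,14,15,16-pentanorlabdan-11-al (CHO = C11 on C9; 5α-H, 9α-H) | O=C[C@H]1[C@](C)(O)CC[C@H]2C(C)(C)CCC[C@]12C | intermediate
5 | allyl bromide | C=CCBr | starting material
6 | (11S)-homoallylic 8α,11-diol (allyl CH2 = C12, CH = C13) | C=CC[C@H](O)[C@H]1[C@](C)(O)CC[C@H]2C(C)(C)CCC[C@]12C | intermediate
7 | acryloyl chloride | C=CC(=O)Cl | starting material
8 | 11-O-acrylate of 6 | C=CC[C@H](OC(=O)C=C)[C@H]1[C@](C)(O)CC[C@H]2C(C)(C)CCC[C@]12C | intermediate
9 | (6S)-6-(8α-hydroxydecalinyl)-5,6-dihydro-2H-pyran-2-one (lactone C=O = C15, C14=C13, C6 = C11) | O=C1C=CC[C@H](O1)[C@H]2[C@](C)(O)CC[C@H]3C(C)(C)CCC[C@]23C | intermediate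
10 | dihydropyranone with exocyclic C8=C17 methylene | O=C1C=CC[C@H](O1)[C@H]2C(=C)CC[C@H]3C(C)(C)CCC[C@]23C | intermediate
11 | vinylmagnesium bromide | C=C[Mg]Br | starting material
12 | (4R,6S)-4-vinyl δ-lactone (vinyl CH = C16 on C13, trans to the C11 substituent) | O=C1C[C@H](C=C)C[C@H](O1)[C@H]2C(=C)CC[C@H]3C(C)(C)CCC[C@]23C | intermediate
13 | potassium 11-hydroxy carboxylate (C11, C13 as in 12) | [K+].[O-]C(=O)C[C@H](C=C)C[C@H](O)[C@H]1C(=C)CC[C@H]2C(C)(C)CCC[C@]12C | intermediate (not isolated)
14 | methyl 11-hydroxy ester (C11, C13 as in 12) | COC(=O)C[C@H](C=C)C[C@H](O)[C@H]1C(=C)CC[C@H]2C(C)(C)CCC[C@]12C | intermediate (not isolated)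
15 | methyl ester, 11-O-triethylsilyl ether (C11, C13 as in 12) | COC(=O)C[C@H](C=C)C[C@H](O[Si](CC)(CC)CC)[C@H]1C(=C)CC[C@H]2C(C)(C)CCC[C@]12C | intermediate
16 | C14 diethyl phosphonite (C14 epimers) | COC(=O)C(P(OCC)OCC)[C@H](C=C)C[C@H](O[Si](CC)(CC)CC)[C@H]1C(=C)CC[C@H]2C(C)(C)CCC[C@]12C | intermediate (not isolated)
17 | C14 diethyl phosphonate (C14 epimers) | COC(=O)C(P(=O)(OCC)OCC)[C@H](C=C)C[C@H](O[Si](CC)(CC)CC)[C@H]1C(=C)CC[C@H]2C(C)(C)CCC[C@]12C | intermediate
18 | 8-oxo 16-aldehyde phosphonate | COC(=O)C(P(=O)(OCC)OCC)[C@H](C=O)C[C@H](O[Si](CC)(CC)CC)[C@H]1C(=O)CC[C@H]2C(C)(C)CCC[C@]12C | intermediate (not isolated)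
19 | 8-oxo 16,16-dimethyl acetal phosphonate | COC(=O)C(P(=O)(OCC)OCC)[C@H](C(OC)OC)C[C@H](O[Si](CC)(CC)CC)[C@H]1C(=O)CC[C@H]2C(C)(C)CCC[C@]12C | intermediate
20 | methyl 16,16-dimethoxy-11β-(triethylsilyloxy)-17-norisocopal-8(14)-en-15-oate (13β-CH(OMe)2) | COC(=O)C1=C2CC[C@H]3C(C)(C)CCC[C@]3(C)[C@H]2[C@@H](O[Si](CC)(CC)CC)C[C@H]1C(OC)OC | intermediate
21 | methyl 11β-hydroxy-16,16-dimethoxy-17-norisocopal-8(14)-en-15-oate | COC(=O)C1=C2CC[C@H]3C(C)(C)CCC[C@]3(C)[C@H]2[C@@H](O)C[C@H]1C(OC)OC | intermediate
22 | (bromomethyl)chlorodimethylsilane | C[Si](C)(Cl)CBr | starting material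
23 | methyl 11β-[(bromomethyl)dimethylsilyl]oxy-16,16-dimethoxy-17-norisocopal-8(14)-en-15-oate | COC(=O)C1=C2CC[C@H]3C(C)(C)CCC[C@]3(C)[C@H]2[C@@H](O[Si](C)(C)CBr)C[C@H]1C(OC)OC | intermediate
24 | tetracyclic siloxane: methyl 16,16-dimethoxy-11β,17-(oxydimethylsilanediyl)isocopalan-15-oate (8β-CH2, 14α-H) | COC(=O)[C@H]1[C@]23CC[C@H]4C(C)(C)CCC[C@]4(C)[C@H]2[C@@H](O[Si](C)(C)C3)C[C@H]1C(OC)OC | intermediate
25 | siloxane 15-alcohol | OC[C@H]1[C@]23CC[C@H]4C(C)(C)CCC[C@]4(C)[C@H]2[C@@H](O[Si](C)(C)C3)C[C@H]1C(OC)OC | intermediate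
26 | siloxane 15-O-tert-butyldiphenylsilyl ether | CC(C)(C)[Si](OC[C@H]1[C@]23CC[C@H]4C(C)(C)CCC[C@]4(C)[C@H]2[C@@H](O[Si](C)(C)C3)C[C@H]1C(OC)OC)(c1ccccc1)c1ccccc1 | intermediate
27 | 11β,17-diol (15-O-silyl ether, 16,16-dimethyl acetal) | CC(C)(C)[Si](OC[C@H]1[C@]2(CO)CC[C@H]3C(C)(C)CCC[C@]3(C)[C@H]2[C@@H](O)C[C@H]1C(OC)OC)(c1ccccc1)c1ccccc1 | intermediate
28 | 3-methylbutanoyl chloride (isovaleryl chloride) | CC(C)CC(=O)Cl | starting material
29 | 17-(3-methylbutanoate) of 27 | CC(C)(C)[Si](OC[C@H]1[C@]2(COC(=O)CC(C)C)CC[C@H]3C(C)(C)CCC[C@]3(C)[C@H]2[C@@H](O)C[C@H]1C(OC)OC)(c1ccccc1)c1ccccc1 | intermediate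
30 | 11β-hydroxy 16-aldehyde | CC(C)(C)[Si](OC[C@H]1[C@]2(COC(=O)CC(C)C)CC[C@H]3C(C)(C)CCC[C@]3(C)[C@H]2[C@@H](O)C[C@H]1C=O)(c1ccccc1)c1ccccc1 | intermediate (not isolated)
31 | bridged 11β,16-lactol, 16-OH exo | O[C@H]1O[C@H]2C[C@@H]1[C@@H](CO[Si](c1ccccc1)(c1ccccc1)C(C)(C)C)[C@]1(COC(=O)CC(C)C)CC[C@H]3C(C)(C)CCC[C@]3(C)[C@@H]21 | intermediate
32 | acetic anhydride | CC(=O)OC(C)=O | starting material
33 | 16-exo-acetate, 15-O-silyl ether | CC(=O)O[C@H]1O[C@H]2C[C@@H]1[C@@H](CO[Si](c1ccccc1)(c1ccccc1)C(C)(C)C)[C@]1(COC(=O)CC(C)C)CC[C@H]3C(C)(C)CCC[C@]3(C)[C@@H]21 | intermediate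
34 | 16-exo-acetate, 15-alcohol | CC(=O)O[C@H]1O[C@H]2C[C@@H]1[C@@H](CO)[C@]1(COC(=O)CC(C)C)CC[C@H]3C(C)(C)CCC[C@]3(C)[C@@H]21 | intermediate
35 | CNP0331370.1: 16-acetoxy-11β,16-epoxy-17-(3-methylbutanoyloxy)isocopalan-15-al | CC(=O)O[C@H]1O[C@H]2C[C@@H]1[C@@H](C=O)[C@]1(COC(=O)CC(C)C)CC[C@H]3C(C)(C)CCC[C@]3(C)[C@@H]21 | target

**Step count and risks**
Total: 23 steps. Longest linear sequence: 23 steps from (+)-sclareolide (1).

Steps most likely to fail:

1. Step 15. The α-silyl radical may be reduced by the stannane before it closes onto the fully substituted C8, whose β-face is also crowded by the pseudoaxial C13 acetal; this would return the simple 11β-silyl ether. Fallback: the acceptor is made smaller and more electrophilic. Setting out from 21, iBu2AlH reduction gives the allylic 11β,15-diol F1. MnO2 oxidises only the allylic primary alcohol and gives the enal F2. Silylation as in step 14 gives the bromomethylsilyl ether of the enal F3. Cyclisation with (Me3Si)3SiH and AIBN (a slower hydrogen donor) gives the siloxane 15-aldehyde F4. NaBH4 reduction then comes back to the route at 25.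

2. Step 12. Addition of the α-branched phosphonate anion to the hindered C8 ketone may be slow, so that enolisation towards C9 with β-elimination of the 11-silyloxy group, or stalling at the β-hydroxy phosphonate, takes over. Fallback: olefination is replaced by Reformatsky addition and dehydration. Setting out from 15, LiN(iPr)2 then CBr4 gives the α-bromo ester F5. Ozonolysis as in step 11 gives the bromo keto aldehyde F6, acetalised in the same flask to the bromo keto acetal F7. SmI2 in THF at −78 °C closes ring C to the β-hydroxy ester F8. Dehydration with SOCl2/pyridine and brief DBU equilibration into conjugation comes back to the route at 20.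

3. Step 10. The ester enolate may attack the chlorophosphite through oxygen, or be quenched by proton exchange, so that C–P bond formation stays incomplete. Fallback: the phosphorus is put on oxygen on purpose and moved to carbon. Setting out from 15, LiN(iPr)2 and ClP(O)(OEt)2 give the ketene acetal phosphate F9. A second equivalent of LiN(iPr)2 induces the 1,3 oxygen-to-carbon phosphoryl shift, which comes back to the route at 17.

**Further compounds**
F1 | step 15 | 11β,15-dihydroxy-16,16-dimethoxy-17-norisocopal-8(14)-ene | OCC1=C2CC[C@H]3C(C)(C)CCC[C@]3(C)[C@H]2[C@@H](O)C[C@H]1C(OC)OC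
F2 | step 15 | 11β-hydroxy-16,16-dimethoxy-17-norisocopal-8(14)-en-15-al | O=CC1=C2CC[C@H]3C(C)(C)CCC[C@]3(C)[C@H]2[C@@H](O)C[C@H]1C(OC)OC
F3 | step 15 | 11β-[(bromomethyl)dimethylsilyl]oxy-16,16-dimethoxy-17-norisocopal-8(14)-en-15-al | O=CC1=C2CC[C@H]3C(C)(C)CCC[C@]3(C)[C@H]2[C@@H](O[Si](C)(C)CBr)C[C@H]1C(OC)OC
F4 | step 15 | siloxane 15-aldehyde (8β-CH2, 14α-H) | O=C[C@H]1[C@]23CC[C@H]4C(C)(C)CCC[C@]4(C)[C@H]2[C@@H](O[Si](C)(C)C3)C[C@H]1C(OC)OC
F5 | step 12 | C14 bromo derivative of 15 (C14 epimers) | COC(=O)C(Br)[C@H](C=C)C[C@H](O[Si](CC)(CC)CC)[C@H]1C(=C)CC[C@H]2C(C)(C)CCC[C@]12C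
F6 | step 12 | C14 bromo 8-oxo 16-aldehyde | COC(=O)C(Br)[C@H](C=O)C[C@H](O[Si](CC)(CC)CC)[C@H]1C(=O)CC[C@H]2C(C)(C)CCC[C@]12C
F7 | step 12 | C14 bromo 8-oxo 16,16-dimethyl acetal | COC(=O)C(Br)[C@H](C(OC)OC)C[C@H](O[Si](CC)(CC)CC)[C@H]1C(=O)CC[C@H]2C(C)(C)CCC[C@]12C
F8 | step 12 | methyl 8-hydroxy-16,16-dimethoxy-11β-(triethylsilyloxy)-17-norisocopalan-15-oate (C8 and C14 not defined; both removed on dehydration) | COC(=O)C1C2(O)CC[C@H]3C(C)(C)CCC[C@]3(C)[C@H]2[C@@H](O[Si](CC)(CC)CC)C[C@H]1C(OC)OC
F9 | step 10 | ketene acetal diethyl phosphate of 15 | COC(OP(=O)(OCC)OCC)=C[C@H](C=C)C[C@H](O[Si](CC)(CC)CC)[C@H]1C(=C)CC[C@H]2C(C)(C)CCC[C@]12C
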